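The earlier runs and the new flask come from a simulation for an exercise; the scatter is artificial.

Late in the two earlier runs, at 50.0 min, the grey flask with 11 mM of solid reagent and the amber flask with 24 mM stand at 16.8% and 16.3% of target, a gap close to the scatter of 0.3 percentage points. So we read the solid as a zero-order feed whose pace does not depend on the charge, and we read the grey solid as lasting to that reading. The grey charge divided by that time gives 0.220 mM min⁻¹, the draw ceiling, the highest mean loss of solid those runs allow.

common to all: substrate 20 mM

| flask | solid reagent | remark | time |
|---|---|---|---|
| grey | 11 mM | run made earlier |  |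
| amber | 24 mM | run made earlier |  |
| flask | 16.0 mM |  | 1.5 h |

| run | time / min | target / % |
|---|---|---|
| grey | 4.00 | 0.9 |
| grey | 6.00 | 2.0 |
| grey | 10.0 | 4.3 |
| grey | 15.0 | 6.0 |
| grey | 25.0 | 10.7 |
| grey | 40.0 | 14.8 |
| grey | 50.0 | 16.8 |
| amber | 4.00 | 1.0 |
| amber | 6.00 | 2.1 |
| amber | 10.0 | 4.3 |
| amber | 15.0 | 7.1 |
| amber | 25.0 | 10.8 |
| amber | 40.0 | 15.4 |
| amber | 50.0 | 16.3 |

(scatter of a reading: 0.3 percentage points)

- given per volume of solution although it is solid: solid reagent
- at the start none of the solid reagent is in solution
- partner is what solid reagent becomes in solution

* the target standing at 1.5 h, as a percentage of the substrate charged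
* concentration of partner in solution at 1.5 h, in percent of saturation

Turn the question round: for solid to be left in the new flask at 90 min, its mean draw has to stay below 0.178 mM min⁻¹. The grey target, at one solid per target, accounts for 0.0672 mM min⁻¹, so that is possible, but the ceiling stands higher, and at the ceiling the flask's charge lasts 72.7 min, less than the time asked. Our reckoning therefore bounds how long solid lasts in the new flask, to no less than 72.7 min, leaves open whether any is left at the asked time, and gives no level of the partner. The forecast goes further, with 21.3% of target (18.5% to 24%) and 100% of saturation (92% to 100%): “16 mM should leave solid present and sat stays about 100%”.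

The flask gives 17.1% of target and 19.1% of saturation, so the two part on the partner by 81 points.

    substrate + partner ⇌ target (K = 122 M⁻¹, k = 10.9 M⁻¹ min⁻¹)
    substrate + partner → isomer of the product (k = 4.06 M⁻¹ min⁻¹)
    solid reagent ⇌ partner, rate k3*(cs3 - [partner]) while solid is left; crystals form when [partner] > cs3 (solubility = 17.0 mM, k = 0.0132 min⁻¹)
    partner → decomposition product (k = 6.58 × 10⁻⁵ min⁻¹)

At 0.750 h the flask holds 41.9% of its solid, a mean draw of 0.207 mM min⁻¹, under the ceiling but above the 0.178 mM min⁻¹ that solid at 90 min required, and the isomer of the product by then stands at 19.4%, more than the target's 15.8%; at 1.50 h the solid is at 0%. The same charges read at 25 min allow, by the ceiling, a loss of 5.50 mM, which leaves at least 65.6% of the solid, and that neighbouring flask holds 66.9%.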